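**Retrosynthetic overview**
1. Quinone 14 ⇐ para-oxidation of the 2,6-dialkylphenol 13 (the bought cresol ring becomes the quinone last).
2. 13 ⇐ carbonylative lactonisation of the (Z)-bromoalkene diol 12 (the only ring built; C=O ends up cis to the chain by retention).
3. 12 ⇐ light-driven nickel/iridium decarboxylative coupling of 1,1-dibromoalkene 7 with the ring-opened lactone 10 (stereocentre bought in the D-glutamic-acid-derived lactone acid 8).
4. 7 ⇐ ortho C-allylation of o-cresol 6 with tribromide 5; 5 ⇐ (2E,6E)-farnesol 1 by terminal epoxidation, glycol cleavage and one-pot dibromo-olefination/bromination.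

Assumption: (2E,6E)-farnesol, o-cresol and (R)-5-oxotetrahydrofuran-2-carboxylic acid (made industrially from D-glutamic acid) are purchased as such.

**Route**

Step 1
Reactants: 1 (2E,6E)-farnesol
Product: 3 rac-(2E,6E)-10,11-epoxyfarnesol, via bromohydrin 2 (not isolated)
Conditions: NBS (1.1 equiv), THF/H2O (3:1), 0 °C; then K2CO3, MeOH, 23 °C
Reagents that add atoms: water, O
Why: Terminal-selective bromohydrin formation (in aqueous THF the coiled polyene exposes the terminal trisubstituted alkene) followed by base-induced epoxide closure; the racemic oxirane carbon is destroyed in step 2.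

Step 2
Reactants: 3 rac-(2E,6E)-10,11-epoxyfarnesol
Product: 4 (4E,8E)-10-hydroxy-4,8-dimethyldeca-4,8-dienal
Conditions: H5IO6 (1.2 equiv), THF/H2O, 0 °C, 1 h
Reagents that add atoms: none
Why: Periodic acid opens the epoxide and cleaves the resulting glycol (Malaprade cleavage), releasing acetone and leaving both E-alkenes and the allylic alcohol intact.

Step 3
Reactants: 4 (4E,8E)-10-hydroxy-4,8-dimethyldeca-4,8-dienal
Product: 5 (2E,6E)-1,11,11-tribromo-3,7-dimethylundeca-2,6,10-triene
Conditions: CBr4 (1.5 equiv), PPh3 (3.0 equiv), 2,6-lutidine, CH2Cl2, −20 → 0 °C; used at once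
Reagents that add atoms: carbon tetrabromide, BrC(Br)(Br)Br
Why: Ramirez–Corey–Fuchs dibromo-olefination of the aldehyde by Ph3P=CBr2, while the Ph3PBr2 formed alongside converts the allylic alcohol into the bromide (Appel-type) and the hindered base traps HBr without quaternising.

Step 4
Reactants: 5 (2E,6E)-1,11,11-tribromo-3,7-dimethylundeca-2,6,10-triene; 6 o-cresol (2-methylphenol)
Product: 7 2-[(2E,6E)-11,11-dibromo-3,7-dimethylundeca-2,6,10-trien-1-yl]-6-methylphenol
Conditions: 6 (3 equiv), NaH (3 equiv), toluene, 0 → 23 °C, 16 h (heterogeneous)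
Reagents that add atoms: none
Why: Kornblum-type heterogeneous C-alkylation: the tight sodium phenoxide ion pair in toluene delivers the only free ortho carbon to the primary allylic bromide by SN2 with retention of the 2E geometry, and the dibromoalkene is inert.

Step 5
Reactants: 8 (R)-5-oxotetrahydrofuran-2-carboxylic acid
Product: 10 (5R)-5-(2-hydroxypropan-2-yl)oxolan-2-one, via acid chloride 9 (not isolated)
Conditions: (COCl)2, cat. DMF, CH2Cl2, 0 → 23 °C, concentrate; then MeMgBr (2.1 equiv), THF, −78 °C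
Reagents that add atoms: methylmagnesium bromide, C[Mg]Br
Why: The acid chloride and the methyl ketone formed from it are far more electrophilic than the γ-lactone, so double Grignard addition gives the tertiary alcohol chemoselectively at −78 °C without enolising the bought stereocentre.

Step 6
Reactants: 7 2-[(2E,6E)-11,11-dibromo-3,7-dimethylundeca-2,6,10-trien-1-yl]-6-methylphenol; 10 (5R)-5-(2-hydroxypropan-2-yl)oxolan-2-one
Product: 12 (3R,6Z,10E,14E)-6-bromo-16-(2-hydroxy-3-methylphenyl)-2,10,14-trimethylhexadeca-6,10,14-triene-2,3-diol, via cesium carboxylate 11 (not isolated)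
Conditions: 10 (2.0 equiv), CsOH·H2O (2.0 equiv), DMSO/H2O (20:1), 23 °C, 1 h; then 7 (1.0 equiv), NiCl2·DME (10 mol %), 4,4′-di-tert-butyl-2,2′-bipyridine (15 mol %), [Ir(dF(CF3)ppy)2(dtbbpy)]PF6 (2 mol %), 450 nm LEDs, 25 °C, Ar, 24 h
Reagents that add atoms: none
Why: Proposed new method: a dual nickel/iridium photoredox decarboxylative alkenylation in which the electrophile is a 1,1-dibromoalkene and the acid is the cesium dihydroxy carboxylate 11 made in the flask by saponifying lactone 10 — the excited trivalent iridium photocatalyst oxidises the carboxylate, loss of CO2 gives the primary radical •CH2CH2CH(OH)CMe2OH two carbons away from the untouched stereocentre, zerovalent nickel inserts into the less hindered C–Br bond trans to the chain, radical capture gives trivalent nickel and reductive elimination forms the C(sp3)–C(sp2) bond leaving the bromine cis to the chain (6Z), the more hindered trisubstituted bromoalkene product resists a second oxidative addition and has too high a triplet energy to be isomerised by the sensitiser, and with no base beyond the carboxylate the phenol stays protonated and harder to oxidise; the closest known reaction types are the nickel/iridium photoredox decarboxylative vinylation of carboxylic acids with simple vinyl halides and the palladium-catalysed trans-selective Negishi monoalkylation of 1,1-dibromoalkenes.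

Step 7
Reactants: 12 (3R,6Z,10E,14E)-6-bromo-16-(2-hydroxy-3-methylphenyl)-2,10,14-trimethylhexadeca-6,10,14-triene-2,3-diol
Product: 13 (3Z,6R)-3-[(4E,8E)-10-(2-hydroxy-3-methylphenyl)-4,8-dimethyldeca-4,8-dien-1-ylidene]-6-(2-hydroxypropan-2-yl)oxan-2-one
Conditions: Pd(OAc)2 (5 mol %), Xantphos (7.5 mol %), CO (1 atm), iPr2NEt, toluene, 70 °C
Reagents that add atoms: carbon monoxide, [C-]#[O+]
Why: Palladium-catalysed intramolecular alkoxycarbonylation (carbonylative lactonisation): zerovalent palladium adds to the vinyl bromide with retention, CO inserts, and the secondary hydroxyl closes the six-membered lactone, fixing the carbonyl cis to the chain (Z) with the carbinol centre unchanged.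

Step 8
Reactants: 13 (3Z,6R)-3-[(4E,8E)-10-(2-hydroxy-3-methylphenyl)-4,8-dimethyldeca-4,8-dien-1-ylidene]-6-(2-hydroxypropan-2-yl)oxan-2-one
Product: 14 2-[(2E,6E,10Z)-10-[(6R)-6-(2-hydroxypropan-2-yl)-2-oxooxan-3-ylidene]-3,7-dimethyldeca-2,6-dien-1-yl]-6-methylcyclohexa-2,5-diene-1,4-dione (CNP0270314.1)
Conditions: (KSO3)2NO (2.5 equiv), KH2PO4 buffer, acetone/H2O, 0 → 23 °C
Reagents that add atoms: potassium nitrosodisulfonate, [K+].[K+].[O]N(S(=O)(=O)[O-])S(=O)(=O)[O-]
Why: Teuber oxidation: the nitrosodisulfonate radical oxidises a 2,6-dialkylphenol with a free para position to the para-quinone under buffered aqueous conditions that leave the alkenes, the lactone and the tertiary alcohol untouched.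

**Compound list**
1 | (2E,6E)-farnesol | OC/C=C(\C)CC/C=C(\C)CCC=C(C)C | starting material
2 | rac-(2E,6E)-10-bromo-3,7,11-trimethyldodeca-2,6-diene-1,11-diol (bromohydrin) | OC/C=C(\C)CC/C=C(\C)CCC(Br)C(C)(C)O | intermediate
3 | rac-(2E,6E)-9-(3,3-dimethyloxiran-2-yl)-3,7-dimethylnona-2,6-dien-1-ol (10,11-epoxyfarnesol) | OC/C=C(\C)CC/C=C(\C)CCC1OC1(C)C | intermediate
4 | (4E,8E)-10-hydroxy-4,8-dimethyldeca-4,8-dienal | OC/C=C(\C)CC/C=C(\C)CCC=O | intermediate
5 | (2E,6E)-1,11,11-tribromo-3,7-dimethylundeca-2,6,10-triene | BrC/C=C(\C)CC/C=C(\C)CCC=C(Br)Br | intermediate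
6 | o-cresol (2-methylphenol) | Cc1ccccc1O | starting material
7 | 2-[(2E,6E)-11,11-dibromo-3,7-dimethylundeca-2,6,10-trien-1-yl]-6-methylphenol | Cc1cccc(C/C=C(\C)CC/C=C(\C)CCC=C(Br)Br)c1O | intermediate
8 | (R)-5-oxotetrahydrofuran-2-carboxylic acid | O=C1CC[C@H](C(=O)O)O1 | starting material
9 | (2R)-5-oxooxolane-2-carbonyl chloride | O=C1CC[C@H](C(=O)Cl)O1 | intermediate
10 | (5R)-5-(2-hydroxypropan-2-yl)oxolan-2-one | O=C1CC[C@H](C(C)(C)O)O1 | intermediate
11 | cesium (4R)-4,5-dihydroxy-5-methylhexanoate | [Cs+].[O-]C(=O)CC[C@@H](O)C(C)(C)O | intermediate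
12 | (3R,6Z,10E,14E)-6-bromo-16-(2-hydroxy-3-methylphenyl)-2,10,14-trimethylhexadeca-6,10,14-triene-2,3-diol | Cc1cccc(C/C=C(\C)CC/C=C(\C)CC/C=C(\Br)CC[C@@H](O)C(C)(C)O)c1O | intermediate
13 | (3Z,6R)-3-[(4E,8E)-10-(2-hydroxy-3-methylphenyl)-4,8-dimethyldeca-4,8-dien-1-ylidene]-6-(2-hydroxypropan-2-yl)oxan-2-one | Cc1cccc(C/C=C(\C)CC/C=C(\C)CC/C=C2/CC[C@H](C(C)(C)O)OC2=O)c1O | intermediate
14 | 2-[(2E,6E,10Z)-10-[(6R)-6-(2-hydroxypropan-2-yl)-2-oxooxan-3-ylidene]-3,7-dimethyldeca-2,6-dien-1-yl]-6-methylcyclohexa-2,5-diene-1,4-dione | CC1=CC(=O)C=C(C/C=C(\C)CC/C=C(\C)CC/C=C2/CC[C@H](C(C)(C)O)OC2=O)C1=O | target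

**Step count**
Total: 8 steps. Longest linear sequence: 7 steps (1, 2, 3, 4, 6, 7, 8 from farnesol); step 5 is the one-step side branch.

**Steps most likely to fail**

Step 6 (the proposed new coupling). The risks are slow oxidation of an unactivated primary carboxylate, quenching of the photocatalyst by the phenol, radical addition to the dibromoalkene instead of capture by nickel, and some double coupling. The fallback makes the same bond by the known palladium-catalysed trans-selective Negishi monoalkylation of 1,1-dibromoalkenes; it sets out from 10 and rejoins the route at 12. Lactone 10 is opened and protected in one operation (2,2-dimethoxypropane, MeOH, cat. TsOH) to methyl 3-[(4R)-2,2,5,5-tetramethyl-1,3-dioxolan-4-yl]propanoate F1. Saponification (LiOH, THF/H2O) gives 3-[(4R)-2,2,5,5-tetramethyl-1,3-dioxolan-4-yl]propanoic acid F2. Iododecarboxylation (PhI(OAc)2, I2, hν) gives (4R)-4-(2-iodoethyl)-2,2,5,5-tetramethyl-1,3-dioxolane F3. Zinc insertion (Zn dust, LiCl, THF) gives [2-[(4R)-2,2,5,5-tetramethyl-1,3-dioxolan-4-yl]ethyl]zinc iodide F4. F4 (2.5 equiv, the first equivalent being consumed by the phenol) is coupled with 7 using PdCl2(DPEphos) in THF at 0–23 °C, giving 2-[(2E,6E,10Z)-11-bromo-3,7-dimethyl-13-[(4R)-2,2,5,5-tetramethyl-1,3-dioxolan-4-yl]trideca-2,6,10-trien-1-yl]-6-methylphenol F5. Aqueous acetic acid removes the acetonide to give 12.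

Step 4 (ortho C-allylation). O-alkylation, para attack or SN2′ attack may erode the yield with an allylic bromide that cannot be stored. The fallback replaces phenoxide alkylation by an aryl-copper substitution; it sets out from 5 and rejoins at 7. Commercial 2-bromo-6-methylphenol is protected (MOMCl, iPr2NEt) as 1-bromo-2-(methoxymethoxy)-3-methylbenzene F6. Bromine–lithium exchange (n-BuLi, THF, −78 °C) gives [2-(methoxymethoxy)-3-methylphenyl]lithium F7. After transmetalation with CuBr·SMe2 this displaces the allylic bromide of 5 to give 1-[(2E,6E)-11,11-dibromo-3,7-dimethylundeca-2,6,10-trien-1-yl]-2-(methoxymethoxy)-3-methylbenzene F8. HCl in MeOH removes the MOM group to give 7.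

Step 7 (carbonylative lactonisation). A hindered trisubstituted vinyl bromide may add slowly to palladium, and the vinylpalladium species could cyclise onto a chain alkene or the product could isomerise at 70 °C. The fallback introduces the carbonyl through the vinyllithium; it sets out from 12 and rejoins at 13. Treatment of 12 with t-BuLi (5.5 equiv, three consumed by the hydroxyl groups) in THF at −78 °C and quenching the configurationally stable vinyllithium with CO2 gives (2Z,6E,10E)-2-[(3R)-3,4-dihydroxy-4-methylpentyl]-12-(2-hydroxy-3-methylphenyl)-6,10-dimethyldodeca-2,6,10-trienoic acid F9. Lactonisation (EDC·HCl, DMAP, CH2Cl2) through the secondary hydroxyl gives 13.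

**Further compounds**
F1 | step 6 | methyl 3-[(4R)-2,2,5,5-tetramethyl-1,3-dioxolan-4-yl]propanoate | COC(=O)CC[C@H]1OC(C)(C)OC1(C)C
F2 | step 6 | 3-[(4R)-2,2,5,5-tetramethyl-1,3-dioxolan-4-yl]propanoic acid | OC(=O)CC[C@H]1OC(C)(C)OC1(C)C
F3 | step 6 | (4R)-4-(2-iodoethyl)-2,2,5,5-tetramethyl-1,3-dioxolane | ICC[C@H]1OC(C)(C)OC1(C)C
F4 | step 6 | [2-[(4R)-2,2,5,5-tetramethyl-1,3-dioxolan-4-yl]ethyl]zinc iodide | I[Zn]CC[C@H]1OC(C)(C)OC1(C)C
F5 | step 6 | 2-[(2E,6E,10Z)-11-bromo-3,7-dimethyl-13-[(4R)-2,2,5,5-tetramethyl-1,3-dioxolan-4-yl]trideca-2,6,10-trien-1-yl]-6-methylphenol | Cc1cccc(C/C=C(\C)CC/C=C(\C)CC/C=C(\Br)CC[C@H]2OC(C)(C)OC2(C)C)c1O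
F6 | step 4 | 1-bromo-2-(methoxymethoxy)-3-methylbenzene | COCOc1c(C)cccc1Br
F7 | step 4 | [2-(methoxymethoxy)-3-methylphenyl]lithium | COCOc1c(C)cccc1[Li]
F8 | step 4 | 1-[(2E,6E)-11,11-dibromo-3,7-dimethylundeca-2,6,10-trien-1-yl]-2-(methoxymethoxy)-3-methylbenzene | COCOc1c(C)cccc1C/C=C(\C)CC/C=C(\C)CCC=C(Br)Br
F9 | step 7 | (2Z,6E,10E)-2-[(3R)-3,4-dihydroxy-4-methylpentyl]-12-(2-hydroxy-3-methylphenyl)-6,10-dimethyldodeca-2,6,10-trienoic acid | Cc1cccc(C/C=C(\C)CC/C=C(\C)CC/C=C(\C(=O)O)CC[C@@H](O)C(C)(C)O)c1O
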